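## Retrosynthetic overview

1. The target comes from threefold PMB-ether cleavage of a tris-PMB trimer that already holds every ring and every carbon stereocentre.
2. The trimer comes from a Michael addition of the β-keto-ester carbon Cq of a bicyclic "dimer" to C9 of a third enedione macrodiolide (ring A); this is the last C–C bond.
3. The dimer comes from an amine–squaramide Michael/aldol [3+2] annulation of a 10,11-dioxo macrodiolide (ring B) with the enedione macrodiolide (ring C); bonds Cq–Cv and Ct–Cu close the cyclopentanone.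
4. Both partners come from one PMB-protected 14-membered macrodiolide, built by Still–Gennari Z-olefination (C3=C4), furan unmasking to the 4-oxo-enoic acid, and Yamaguchi lactonisation (O7–C8).
5. Building blocks are ethyl sorbate (Shi epoxidation, PMBOH opening), 4-(furan-2-yl)butan-2-one (enzymatic reduction) and a phosphonoacetic acid. Ring order: the 14-membered ring first (used three times, one copy oxidised), the cyclopentanone last.

Assumption: the Still–Gennari acid and the L-fructose-derived Shi ketone are taken as catalogue items.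

Labels: macrodiolide locants are O1, C2(=O), C3=C4, C5, C6, O7, C8(=O), C9=C10, C11(=O), C12, C13, C14. In the five-membered ring, Cq is the quaternary carbon, Ck the ring ketone, Ct the tertiary carbinol, Cu the CH bearing the ring C ketone, and Cv the CH bearing the ring C ester. Ring A is pendant on Cq, ring B bridges Cq/Ct, ring C is fused at Cu/Cv.

Catalysts:
- ent-Shi ketone = 1,2:4,5-di-O-isopropylidene-β-L-erythro-2,3-hexodiulo-2,6-pyranose.
- KRED = NADPH-dependent (S)-selective (Prelog) ketoreductase.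
- QN-SQ = 3-{[3,5-bis(trifluoromethyl)phenyl]amino}-4-{[(8α,9S)-6′-methoxycinchonan-9-yl]amino}cyclobut-3-ene-1,2-dione.
- QD-SQ = its pseudoenantiomer with the (9R)-6′-methoxycinchonan-9-yl group (from quinidine).

## Route

Step 1
Reactants: 1 ethyl (2E,4E)-hexa-2,4-dienoate (ethyl sorbate)
Product: 2 ethyl (2E,4S,5S)-4,5-epoxyhex-2-enoate
Conditions: ent-Shi ketone (30 mol%), KHSO5 (as 2KHSO5·KHSO4·K2SO4), K2CO3, Bu4NHSO4, MeCN/(MeO)2CH2–aq. Na2B4O7 buffer (pH 10.5), 0 °C
Reagents that add atoms: potassium peroxymonosulfate, [K+].[O-]S(=O)(=O)OO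
Why: Shi epoxidation; the chiral dioxirane attacks only the electron-richer distal (4,5) olefin of the dienoate through a spiro transition state, and the L-fructose-derived ketone gives the (4S,5S) trans-epoxide, the first stereocentres of the route.

Step 2
Reactants: 2 ethyl (2E,4S,5S)-4,5-epoxyhex-2-enoate
Product: 3 ethyl (2E,4R,5S)-5-hydroxy-4-[(4-methoxybenzyl)oxy]hex-2-enoate
Conditions: 4-MeOC6H4CH2OH (3 equiv), BF3·OEt2 (10 mol%), CH2Cl2, −40 → −20 °C
Reagents that add atoms: 4-methoxybenzyl alcohol, COc1ccc(CO)cc1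
Why: Lewis-acid-catalysed SN2 alcoholysis of the vinyl epoxide at the allylic carbon C4 with inversion (4S → 4R) while C5–O is retained, giving the anti 4,5-dioxygen pattern with the two oxygens already differentiated.

Step 3
Reactants: 3 ethyl (2E,4R,5S)-5-hydroxy-4-[(4-methoxybenzyl)oxy]hex-2-enoate
Product: 4 ethyl (2E,4R,5S)-4-[(4-methoxybenzyl)oxy]-5-[(triethylsilyl)oxy]hex-2-enoate
Conditions: Et3SiCl, imidazole, DMF, 0 °C
Reagents that add atoms: chlorotriethylsilane, CC[Si](Cl)(CC)CC
Why: Standard silylation; the temporary TES ether stops the 5-OH from lactonising onto the Z-enoate that is made in step 7.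

Step 4
Reactants: 4 ethyl (2E,4R,5S)-4-[(4-methoxybenzyl)oxy]-5-[(triethylsilyl)oxy]hex-2-enoate
Product: 6 (2S,3S)-2-[(4-methoxybenzyl)oxy]-3-[(triethylsilyl)oxy]butanal, via ozonide 5 (not isolated)
Conditions: O3, CH2Cl2, −78 °C (stop at first blue tint); then PPh3, −78 °C → rt; used crude
Reagents that add atoms: ozone, [O-][O+]=O
Why: Ozonolysis with reductive work-up cuts the E-enoate (which only served to direct steps 1 and 2) to the α-alkoxy aldehyde without touching either stereocentre.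

Step 5
Reactants: 7 4-(furan-2-yl)butan-2-one
Product: 8 (2S)-4-(furan-2-yl)butan-2-ol
Conditions: KRED, NADP+ (cat.), i-PrOH, aq. KH2PO4/K2HPO4 buffer pH 7, 30 °C
Reagents that add atoms: none
Why: Biocatalytic ketone reduction with Prelog selectivity delivers hydride to the Re face of the methyl ketone and gives the (S)-carbinol (future C14) in high ee.

Step 6
Reactants: 8 (2S)-4-(furan-2-yl)butan-2-ol, 9 2-[bis(2,2,2-trifluoroethoxy)phosphoryl]acetic acid
Product: 10 (2S)-4-(furan-2-yl)butan-2-yl 2-[bis(2,2,2-trifluoroethoxy)phosphoryl]acetate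
Conditions: EDC·HCl, DMAP (10 mol%), CH2Cl2, 0 °C → rt
Reagents that add atoms: none
Why: Steglich-type carbodiimide esterification forms the C2–O1 ester with retention at C14 and installs the Still–Gennari reagent in the same operation.

Step 7
Reactants: 10 (2S)-4-(furan-2-yl)butan-2-yl 2-[bis(2,2,2-trifluoroethoxy)phosphoryl]acetate, 6 (2S,3S)-2-[(4-methoxybenzyl)oxy]-3-[(triethylsilyl)oxy]butanal
Product: 11 (2S)-4-(furan-2-yl)butan-2-yl (2Z,4R,5S)-4-[(4-methoxybenzyl)oxy]-5-[(triethylsilyl)oxy]hex-2-enoate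
Conditions: KN(SiMe3)2, 18-crown-6, THF, −78 °C; then 6, −78 °C
Reagents that add atoms: none
Why: Still–Gennari olefination; fast irreversible collapse of the trifluoroethyl phosphonate adduct gives the Z-enoate (C3=C4) and joins the two fragments without epimerising the α-alkoxy aldehyde.

Step 8
Reactants: 11 (2S)-4-(furan-2-yl)butan-2-yl (2Z,4R,5S)-4-[(4-methoxybenzyl)oxy]-5-[(triethylsilyl)oxy]hex-2-enoate
Product: 14 (2E,7S)-7-{[(2Z,4R,5S)-4-[(4-methoxybenzyl)oxy]-5-[(triethylsilyl)oxy]hex-2-enoyl]oxy}-4-oxooct-2-enoic acid, via Z-keto-enal 12 (not isolated), via E-keto-enal 13 (not isolated)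
Conditions: NBS, NaHCO3, acetone/H2O (10:1), −20 °C; pyridine, rt; then NaClO2, NaH2PO4, 2-methylbut-2-ene, t-BuOH/H2O, 0 °C → rt
Reagents that add atoms: water, O; sodium chlorite, [Na+].[O-]Cl=O
Why: Oxidative furan ring opening gives the cis 4-oxo-enal, pyridine isomerises it to trans, and Pinnick oxidation gives the (E)-4-oxo-2-enoic acid (C8–C11), the furan having served as a masked enedione acid.

Step 9
Reactants: 14 (2E,7S)-7-{[(2Z,4R,5S)-4-[(4-methoxybenzyl)oxy]-5-[(triethylsilyl)oxy]hex-2-enoyl]oxy}-4-oxooct-2-enoic acid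
Product: 15 (2E,7S)-7-{[(2Z,4R,5S)-5-hydroxy-4-[(4-methoxybenzyl)oxy]hex-2-enoyl]oxy}-4-oxooct-2-enoic acid
Conditions: HF·pyridine, pyridine, THF, 0 °C; used at once
Reagents that add atoms: none
Why: Buffered fluoride cleavage of the secondary TES ether leaves the PMB ether, the Z-enoate and the enedione acid intact.

Step 10
Reactants: 15 (2E,7S)-7-{[(2Z,4R,5S)-5-hydroxy-4-[(4-methoxybenzyl)oxy]hex-2-enoyl]oxy}-4-oxooct-2-enoic acid
Product: 17 (3Z,5R,6S,9E,14S)-5-[(4-methoxybenzyl)oxy]-6,14-dimethyl-1,7-dioxacyclotetradeca-3,9-diene-2,8,11-trione, via mixed anhydride 16 (not isolated)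
Conditions: 2,4,6-Cl3C6H2COCl, Et3N, THF, rt; then syringe-pump addition to DMAP, toluene (1 mM), 40 °C
Reagents that add atoms: none
Why: Yamaguchi macrolactonisation closes the 14-membered ring at O7–C8 with retention at C6; acylation by the activated acid outruns attack of the 5-OH on the hindered secondary-alkyl Z-enoate.

Step 11
Reactants: 17 (3Z,5R,6S,9E,14S)-5-[(4-methoxybenzyl)oxy]-6,14-dimethyl-1,7-dioxacyclotetradeca-3,9-diene-2,8,11-trione
Product: 19 (3Z,5R,6S,14S)-5-[(4-methoxybenzyl)oxy]-6,14-dimethyl-1,7-dioxacyclotetradec-3-ene-2,8,10,11-tetrone, via epoxide 18 (not isolated)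
Conditions: t-BuOOH (1.2 equiv), DBU (1.5 equiv), CH2Cl2, 0 °C → rt; pH 4 work-up; used within hours
Reagents that add atoms: tert-butyl hydroperoxide, CC(C)(C)OO
Why: Weitz–Scheffer epoxidation is selective for the doubly activated C9=C10 over the Z-enoate; DBU then removes the ketone-α epoxide proton H10 and opens the C9–O bond (E1cB-type epoxy-ketone to enolised 1,2-dione isomerisation), so the oxygen stays on C10 and both epoxide centres are erased.

Step 12
Reactants: 19 (3Z,5R,6S,14S)-5-[(4-methoxybenzyl)oxy]-6,14-dimethyl-1,7-dioxacyclotetradec-3-ene-2,8,10,11-tetrone, 17 (3Z,5R,6S,9E,14S)-5-[(4-methoxybenzyl)oxy]-6,14-dimethyl-1,7-dioxacyclotetradeca-3,9-diene-2,8,11-trione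
Product: 21 bis-PMB bicyclic dimer with a 2-hydroxycyclopentanone core Cq(H)–Ck(=O)–Ct(OH)–Cu–Cv (Cq S, Ct S, Cu S, Cv S), ring B bridging Cq/Ct and ring C trans-fused at Cu/Cv, via Michael adduct 20 (not isolated)
Conditions: QN-SQ (10 mol%), 4 Å MS, CH2Cl2, −20 °C → rt; 19:17 = 1:1
Reagents that add atoms: none
Why: Proposed new method: a catalytic asymmetric formal [3+2] Michael/aldol annulation between two macrocycles. The quinuclidine of QN-SQ deprotonates the enolised dione ester 19 (C9–H, a vinylogous acid), and the squaramide NH pair binds the C11 ketone of 17, so C9 of 19 adds to the Re face of C9 of 17 (β to the ketone), setting Cv as S. The resulting catalyst-bound ketone enolate at C10 then closes 5-enolexo onto the adjacent, highly electrophilic C11 carbonyl of the 1,2-dione. This places the ring C acyl trans to the ring C ester (Cu S) and the new OH syn to that acyl. The Cq ester and the Ct chain must be cis because both belong to ring B (Ct S, Cq–H S). The closest known reactions are amine–thiourea/squaramide Michael–aldol cascades of cyclic 1,2-diones with nitroalkenes or enals, which give bicyclic α-hydroxy ketones; acyclic 3,4-dioxo esters, γ-keto-enoate acceptors and macrocyclic partners have not been shown.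

Step 13
Reactants: 21 bis-PMB bicyclic dimer, 17 (3Z,5R,6S,9E,14S)-5-[(4-methoxybenzyl)oxy]-6,14-dimethyl-1,7-dioxacyclotetradeca-3,9-diene-2,8,11-trione
Product: 22 tris-PMB trimer (the target with its three secondary OH groups as 4-methoxybenzyl ethers; Cq S, ring A C9 R)
Conditions: QD-SQ (20 mol%), toluene (0.5 M), rt; 17 (1.5 equiv)
Reagents that add atoms: none
Why: Bifunctional cinchona–squaramide Michael addition of a cyclic β-keto ester to an enone-type acceptor; ring B blocks one face of the Cq enolate so the new bond forms anti to it (Cq S), and the pseudoenantiomeric catalyst presents the Si face of C9 of 17 (ring A C9 R), opposite to the face used in step 12.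

Step 14
Reactants: 22 tris-PMB trimer
Product: 23 CNP0072185.1 (target)
Conditions: DDQ (4 equiv), CH2Cl2/aq. NaH2PO4–Na2HPO4 buffer pH 7 (10:1), 0 °C → rt
Reagents that add atoms: none
Why: Oxidative PMB-ether cleavage under neutral conditions frees the three allylic hydroxyls without disturbing the β-keto ester, the tertiary ketol or the Z-enoates.

## Compound list

1 | ethyl (2E,4E)-hexa-2,4-dienoate | CCOC(=O)/C=C/C=C/C | starting material
2 | ethyl (2E,4S,5S)-4,5-epoxyhex-2-enoate | CCOC(=O)/C=C/[C@@H]1O[C@H]1C | intermediate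
3 | ethyl (2E,4R,5S)-5-hydroxy-4-[(4-methoxybenzyl)oxy]hex-2-enoate | CCOC(=O)/C=C/[C@@H](OCc1ccc(OC)cc1)[C@H](C)O | intermediate
4 | ethyl (2E,4R,5S)-4-[(4-methoxybenzyl)oxy]-5-[(triethylsilyl)oxy]hex-2-enoate | CCOC(=O)/C=C/[C@@H](OCc1ccc(OC)cc1)[C@H](C)O[Si](CC)(CC)CC | intermediate
5 | ozonide: ethyl 5-{(1S,2S)-1-[(4-methoxybenzyl)oxy]-2-[(triethylsilyl)oxy]propyl}-1,2,4-trioxolane-3-carboxylate (ring carbons unassigned, mixture) | CCOC(=O)C1OOC(O1)[C@@H](OCc2ccc(OC)cc2)[C@H](C)O[Si](CC)(CC)CC | intermediate (not isolated)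
6 | (2S,3S)-2-[(4-methoxybenzyl)oxy]-3-[(triethylsilyl)oxy]butanal | O=C[C@@H](OCc1ccc(OC)cc1)[C@H](C)O[Si](CC)(CC)CC | intermediate
7 | 4-(furan-2-yl)butan-2-one | CC(=O)CCc1ccco1 | starting material
8 | (2S)-4-(furan-2-yl)butan-2-ol | C[C@H](O)CCc1ccco1 | intermediate
9 | 2-[bis(2,2,2-trifluoroethoxy)phosphoryl]acetic acid | OC(=O)CP(=O)(OCC(F)(F)F)OCC(F)(F)F | starting material
10 | (2S)-4-(furan-2-yl)butan-2-yl 2-[bis(2,2,2-trifluoroethoxy)phosphoryl]acetate | C[C@@H](CCc1ccco1)OC(=O)CP(=O)(OCC(F)(F)F)OCC(F)(F)F | intermediate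
11 | (2S)-4-(furan-2-yl)butan-2-yl (2Z,4R,5S)-4-[(4-methoxybenzyl)oxy]-5-[(triethylsilyl)oxy]hex-2-enoate | C[C@@H](CCc1ccco1)OC(=O)/C=C\[C@@H](OCc1ccc(OC)cc1)[C@H](C)O[Si](CC)(CC)CC | intermediate
12 | Z-keto-enal: (2S,6Z)-5,8-dioxooct-6-en-2-yl (2Z,4R,5S)-4-[(4-methoxybenzyl)oxy]-5-[(triethylsilyl)oxy]hex-2-enoate | C[C@@H](CCC(=O)/C=C\C=O)OC(=O)/C=C\[C@@H](OCc1ccc(OC)cc1)[C@H](C)O[Si](CC)(CC)CC | intermediate (not isolated)
13 | E-keto-enal: (2S,6E)-5,8-dioxooct-6-en-2-yl (2Z,4R,5S)-4-[(4-methoxybenzyl)oxy]-5-[(triethylsilyl)oxy]hex-2-enoate | C[C@@H](CCC(=O)/C=C/C=O)OC(=O)/C=C\[C@@H](OCc1ccc(OC)cc1)[C@H](C)O[Si](CC)(CC)CC | intermediate (not isolated)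
14 | (2E,7S)-7-{[(2Z,4R,5S)-4-[(4-methoxybenzyl)oxy]-5-[(triethylsilyl)oxy]hex-2-enoyl]oxy}-4-oxooct-2-enoic acid | C[C@@H](CCC(=O)/C=C/C(=O)O)OC(=O)/C=C\[C@@H](OCc1ccc(OC)cc1)[C@H](C)O[Si](CC)(CC)CC | intermediate
15 | (2E,7S)-7-{[(2Z,4R,5S)-5-hydroxy-4-[(4-methoxybenzyl)oxy]hex-2-enoyl]oxy}-4-oxooct-2-enoic acid (seco acid) | C[C@@H](CCC(=O)/C=C/C(=O)O)OC(=O)/C=C\[C@@H](OCc1ccc(OC)cc1)[C@H](C)O | intermediate
16 | mixed anhydride of 15 with 2,4,6-trichlorobenzoic acid | C[C@@H](CCC(=O)/C=C/C(=O)OC(=O)c1c(Cl)cc(Cl)cc1Cl)OC(=O)/C=C\[C@@H](OCc1ccc(OC)cc1)[C@H](C)O | intermediate (not isolated)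
17 | (3Z,5R,6S,9E,14S)-5-[(4-methoxybenzyl)oxy]-6,14-dimethyl-1,7-dioxacyclotetradeca-3,9-diene-2,8,11-trione (PMB enedione macrodiolide) | C[C@@H]1OC(=O)/C=C/C(=O)CC[C@H](C)OC(=O)/C=C\[C@H]1OCc2ccc(OC)cc2 | intermediate
18 | trans-9,10-epoxide of 17 (both face isomers; epoxide carbons left unassigned) | C[C@@H]1OC(=O)C3OC3C(=O)CC[C@H](C)OC(=O)/C=C\[C@H]1OCc2ccc(OC)cc2 | intermediate (not isolated)
19 | (3Z,5R,6S,14S)-5-[(4-methoxybenzyl)oxy]-6,14-dimethyl-1,7-dioxacyclotetradec-3-ene-2,8,10,11-tetrone (drawn as the tetrone; the C9=C10 enol is the main tautomer) | C[C@@H]1OC(=O)CC(=O)C(=O)CC[C@H](C)OC(=O)/C=C\[C@H]1OCc2ccc(OC)cc2 | intermediate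
20 | Michael adduct: C9 of 19 bonded to C9 of 17 (new centre S, C10 of that ring now CH2; the C9 centre of the tetrone ring is enolisable and unassigned) | O=C1O[C@@H](C)[C@H](OCc2ccc(OC)cc2)/C=C\C(=O)O[C@@H](C)CCC(=O)C(=O)C1[C@@H]3CC(=O)CC[C@H](C)OC(=O)/C=C\[C@@H](OCc4ccc(OC)cc4)[C@H](C)OC3=O | intermediate (not isolated)
21 | bis-PMB bicyclic dimer: 2-hydroxycyclopentanone core (Cq–H S, Ct S, Cu S, Cv S), ring B bridging Cq/Ct, ring C trans-fused at Cu/Cv | [C@@H]23C(=O)O[C@@H](C)[C@H](OCc4ccc(OC)cc4)/C=C\C(=O)O[C@@H](C)CC[C@@](O)(C2=O)[C@H]2C(=O)CC[C@H](C)OC(=O)/C=C\[C@@H](OCc5ccc(OC)cc5)[C@H](C)OC(=O)[C@@H]23 | intermediate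
22 | tris-PMB trimer (target with its three secondary hydroxyls as 4-methoxybenzyl ethers) | C[C@@H]1OC(=O)[C@@H]([C@@]23C(=O)O[C@@H](C)[C@H](OCc4ccc(OC)cc4)/C=C\C(=O)O[C@@H](C)CC[C@@](O)(C2=O)[C@H]2C(=O)CC[C@H](C)OC(=O)/C=C\[C@@H](OCc5ccc(OC)cc5)[C@H](C)OC(=O)[C@@H]23)CC(=O)CC[C@H](C)OC(=O)/C=C\[C@H]1OCc6ccc(OC)cc6 | intermediate
23 | CNP0072185.1 | C[C@@H]1OC(=O)[C@@H]([C@@]23C(=O)O[C@@H](C)[C@H](O)/C=C\C(=O)O[C@@H](C)CC[C@@](O)(C2=O)[C@H]2C(=O)CC[C@H](C)OC(=O)/C=C\[C@@H](O)[C@H](C)OC(=O)[C@@H]23)CC(=O)CC[C@H](C)OC(=O)/C=C\[C@H]1O | target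

## Step count and risks

Total step count: 14. Longest linear sequence: 12 steps (steps 1–4 and 7–14); steps 5–6 form the side branch.

Steps most likely to fail:

Step 12 (the proposed annulation). The cascade may stop at the open adduct, add to the wrong face of C9, or let the product react on with more 17. The assignment of QN-SQ to the Re face and QD-SQ to the Si face is a working model that has to be checked first. The fallback uses known chemistry, sets out from 19 and 17 and comes back at 21. The two bonds are made in separate operations: a plain tertiary-amine Michael addition (Et3N, 5 mol%, CH2Cl2, 0 °C) is stopped at Michael adduct 20, which is isolated and its C9 epimers separated (the unwanted one is recycled by base-induced retro-Michael). The ring is then closed by a known enamine-type 5-enolexo aldol (pyrrolidine/AcOH or L-proline, DMSO, rt). Since 20 is already listed, this fallback makes no compound outside the list (F0).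

Step 11 (enedione to tetrone). The epoxide may open toward the 2,4-dioxo isomer, or the enolised 1,2-dione may degrade under DBU. The fallback sets out from 17 and comes back at 19, and fixes the position of the oxygen by known steps. Ketone-directed 1,4-hydrosilylation (Et3SiH, RhCl(PPh3)3 2 mol%, benzene, 50 °C) delivers hydride to C9 and gives the C10=C11 triethylsilyl enol ether F1. Rubottom oxidation (mCPBA, NaHCO3, CH2Cl2, 0 °C; then aqueous citric acid) gives the 10-hydroxy-11-ketone F2. Dess–Martin periodinane (CH2Cl2, rt) oxidises F2 to 19.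

Step 13 (quaternary centre). The hindered Cq–H may not add, the ketol may undergo retro-aldol, or C9 of ring A may form with the wrong configuration. The fallback reverses the order of the two C–C bond formations; it sets out from 19 and 17 and comes back at 22. QD-SQ-catalysed Michael addition of the still unhindered 19 to the Si face of 17 first gives the ring A–ring B Michael adduct F3. The step-12 annulation (QN-SQ, second equivalent of 17) is then run on F3, creating Cq, Cv, Cu and Ct in the ring-forming event and giving 22 directly.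

## Further compounds

F1 | step 11 | C10=C11 triethylsilyl enol ether of 17: (3Z,5R,6S,14S)-5-[(4-methoxybenzyl)oxy]-6,14-dimethyl-11-[(triethylsilyl)oxy]-1,7-dioxacyclotetradeca-3,10-diene-2,8-dione (enol ether geometry not controlled) | C[C@@H]1OC(=O)CC=C(O[Si](CC)(CC)CC)CC[C@H](C)OC(=O)/C=C\[C@H]1OCc2ccc(OC)cc2
F2 | step 11 | (3Z,5R,6S,14S)-10-hydroxy-5-[(4-methoxybenzyl)oxy]-6,14-dimethyl-1,7-dioxacyclotetradec-3-ene-2,8,11-trione (C10 epimers) | C[C@@H]1OC(=O)CC(O)C(=O)CC[C@H](C)OC(=O)/C=C\[C@H]1OCc2ccc(OC)cc2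
F0 | step 12 | none | none
F3 | step 13 | ring A–ring B Michael adduct: C9 of 19 bonded to C9 of 17 (ring A C9 R; the C9 centre of the tetrone ring enolisable and unassigned) | C[C@@H]1OC(=O)[C@@H](C3C(=O)O[C@@H](C)[C@H](OCc4ccc(OC)cc4)/C=C\C(=O)O[C@@H](C)CCC(=O)C3=O)CC(=O)CC[C@H](C)OC(=O)/C=C\[C@H]1OCc2ccc(OC)cc2
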